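Compare the two clocks of this flask on a logarithmic scale.

- autumn: substrate 0.24 M; gas phase 76 mM (held); catalyst 0.24 mM; the very flask that is asked about, followed so far
- flask: substrate 0.24 M; gas phase 76 mM (held); catalyst 0.24 mM; time 8.0 min

autumn run (percent of the substrate charged)

| time / min | target / % | substrate / % |
|---|---|---|
| 0.167 | 40.9 | 40.2 |
| 0.250 | 57.2 | 19.1 |
| 0.833 | 47.1 | 0 |
| 2.50 | 16.9 | 0.3 |

(standard deviation of a reading: 0.5 percentage points)

- at the start none of the gas phase is in solution

* the best time, 8.0 min at the latest, for target
* the amount of target, in percent of the substrate charged, at that time

In the autumn run, which is this same flask, substrate falls from 40.2% to 19.1% between 0.167 min and 0.250 min, read as an apparent first-order constant of 8.97 min⁻¹ for that stretch of the run. Target later falls from 47.1% to 16.9%, read as 0.615 min⁻¹. These readings lie 1.16 decades apart; this clock gap, the decimal logarithm of the fast constant over the slow one, serves both settings.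

Time comes first. If the two apparent constants are treated as two first-order steps in series, a rough estimate, the gap places the peak at 0.321 min, and the peak keeps 82.1% of what the side losses leave. The early balance of substrate plus target reads 81.1%, so this reckoning, made here, gives about 66.6% target.

Catalyst comes second. If the fast constant follows its charge, cutting the charge narrows the gap by the logarithm of the cut and lowers the peak.

The forecast says 0.37 min (0.3 min to 0.45 min) and 62.5% (60% to 65%), on the ground that “peak comes where formation equals loss”. Its time is later than the reckoning here, and its height lower.

The simulation of this flask gives 67.8% target at 0.370 min, with 1.92% substrate still present.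

    2 substrate → homo dimer (k = 0.0652 M⁻¹ s⁻¹)
    target ⇌ isomer of the product (K = 8.60, k = 0.0145 s⁻¹)
    substrate + dissolved gas + catalyst → catalyst + target (k = 60900 M⁻² s⁻¹)
    gas phase ⇌ dissolved gas, rate k4*(csat - [dissolved gas]) (kL = 0.159 s⁻¹)

The peak time from the gap, 0.321 min, stands earlier than the computed one. The slowness of the gas transfer holds the peak down: without it, highest target in this flask rises from 67.8% to 93.0%, an effect larger than the 15 percentage points from removing the passing of target into isomer of the product.

With 9.6 × 10⁻⁵ M catalyst in the neighbour flask, scaling the fast constant with the charge puts the estimated gap at 0.766 decades, which keeps 69.4% and so gives about 56.3% target. The simulation of that flask gives 62.6%, lower than in the first flask but above this reckoning.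

The data are calculated for an exercise, and the scatter is random.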